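## Retrosynthetic overview

1. Target ⇐ removal of three MOM groups from a protected flavanone. Ring C is closed last by an intramolecular Mitsunobu etherification (inversion) of a (3R)-β-hydroxy ketone; the only free phenol is the one next to the lavandulyl group, so it becomes O-1.
2. (3R)-β-Hydroxy ketone ⇐ SmI2 opening of a (2R,3S)-epoxy ketone ⇐ Juliá–Colonna epoxidation of a chalcone.
3. Chalcone ⇐ key C–C bond: Claisen–Schmidt aldol condensation of the ring A methyl ketone with the ring B aldehyde.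
4. Ring A ketone ⇐ Negishi sp3–sp2 coupling of lavandulylzinc iodide with a 3-iodoacetophenone made from 2',6'-dihydroxy-4'-methoxyacetophenone; lavandulyl stereocentre ⇐ Evans deconjugative α-prenylation.
5. Ring B aldehyde ⇐ isovanillin (Baeyer–Villiger, Vilsmeier–Haack). Rings A and B are bought as arenes; ring C is the only ring formed.

Assumption: 2',6'-dihydroxy-4'-methoxyacetophenone, isovanillin, (S)-4-benzyl-2-oxazolidinone and poly-L-leucine are bought.

Note: "lavandulyl" = 5-methyl-2-(prop-1-en-2-yl)hex-4-en-1-yl. Its stereocentre keeps one geometry from 7 to 30; the descriptor reads S while C-1 carries C=O, OH, I or Zn, and R once C-1 carries the arene (CIP ranking only). The target is (2S) at the flavanone carbon and (R) at the lavandulyl carbon.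

## Route

Step 1
Reactants: 1 (S)-4-benzyl-2-oxazolidinone; 2 senecioyl chloride (3-methylbut-2-enoyl chloride)
Product: 4 (4S)-4-benzyl-3-(3-methylbut-2-enoyl)oxazolidin-2-one, via N-lithio oxazolidinone 3 (not isolated)
Conditions: n-BuLi, THF, −78 °C; then 2, −78 → 0 °C
Reagents that add atoms: none
Why: N-acylation of the lithiated auxiliary by the acid chloride (nucleophilic acyl substitution) is fast at low temperature and avoids amine bases that would deconjugate the senecioyl unit.

Step 2
Reactants: 4 (4S)-4-benzyl-3-(3-methylbut-2-enoyl)oxazolidin-2-one; 5 prenyl bromide (1-bromo-3-methylbut-2-ene)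
Product: 7 (4S)-4-benzyl-3-[(2S)-5-methyl-2-(prop-1-en-2-yl)hex-4-enoyl]oxazolidin-2-one, via sodium dienolate 6 (not isolated)
Conditions: NaN(SiMe3)2, THF, −78 °C; then 5, −78 → −40 °C
Reagents that add atoms: none
Why: Evans deconjugative α-alkylation: γ-deprotonation gives the chelated (Z)-dienolate, which is prenylated at the α-carbon on the face opposite the 4-benzyl group, setting the lavandulyl stereocentre (2S, by analogy with Evans allylation) and leaving the isopropenyl group; the minor diastereomer is removed by chromatography.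

Step 3
Reactants: 7 (4S)-4-benzyl-3-[(2S)-5-methyl-2-(prop-1-en-2-yl)hex-4-enoyl]oxazolidin-2-one
Product: 8 (S)-lavandulol [(2S)-5-methyl-2-(prop-1-en-2-yl)hex-4-en-1-ol]
Conditions: LiBH4, MeOH (1 equiv), Et2O, 0 °C
Reagents that add atoms: none
Why: Reductive cleavage of the imide by LiBH4 releases the primary alcohol and the recoverable auxiliary under conditions too mild to epimerise or conjugate the β,γ-unsaturated α-centre.

Step 4
Reactants: 8 (S)-lavandulol
Product: 9 (S)-lavandulyl iodide [(3S)-3-(iodomethyl)-2,6-dimethylhepta-1,5-diene]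
Conditions: PPh3, I2, imidazole, CH2Cl2, 0 °C → rt
Reagents that add atoms: iodine (II)
Why: Appel-type iodination is an SN2 displacement at the primary carbon, so the adjacent stereocentre and both alkenes are untouched.

Step 5
Reactants: 10 1-(2,6-dihydroxy-4-methoxyphenyl)ethan-1-one
Product: 11 1-[2-hydroxy-4-methoxy-6-(methoxymethoxy)phenyl]ethan-1-one
Conditions: MOMCl (1.1 equiv), i-Pr2NEt, CH2Cl2, 0 °C → rt
Reagents that add atoms: chloromethyl methyl ether (COCCl)
Why: Mono-O-alkylation of the symmetric diol stops cleanly because the remaining phenol is held in a strong hydrogen bond to the ketone; this differentiates the future 5-OH (MOM) from the future O-1.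

Step 6
Reactants: 11 1-[2-hydroxy-4-methoxy-6-(methoxymethoxy)phenyl]ethan-1-one
Product: 12 1-[2-hydroxy-3-iodo-4-methoxy-6-(methoxymethoxy)phenyl]ethan-1-one
Conditions: BnMe3N+ ICl2− (1.0 equiv), NaHCO3, CH2Cl2/MeOH, rt
Reagents that add atoms: benzyltrimethylammonium dichloroiodate (C[N+](C)(C)Cc1ccccc1.Cl[I-]Cl)
Why: Electrophilic aromatic iodination with this reagent goes ortho to the free chelated phenol (the less hindered of the two open positions), placing iodine at the future C-8; bicarbonate protects the MOM ether from HCl.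

Step 7
Reactants: 12 1-[2-hydroxy-3-iodo-4-methoxy-6-(methoxymethoxy)phenyl]ethan-1-one
Product: 13 1-[2-(tert-butyldimethylsilyloxy)-3-iodo-4-methoxy-6-(methoxymethoxy)phenyl]ethan-1-one
Conditions: TBSCl, imidazole, 4-dimethylaminopyridine (cat.), DMF, 40 °C
Reagents that add atoms: tert-butyldimethylsilyl chloride (CC(C)(C)[Si](C)(C)Cl)
Why: Silylation gives temporary protection, because a free phenol would protonate the organozinc and an o-allyloxy aryl iodide would undergo Heck cyclisation under palladium catalysis.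

Step 8
Reactants: 9 (S)-lavandulyl iodide; 13 1-[2-(tert-butyldimethylsilyloxy)-3-iodo-4-methoxy-6-(methoxymethoxy)phenyl]ethan-1-one
Product: 15 1-{2-(tert-butyldimethylsilyloxy)-4-methoxy-6-(methoxymethoxy)-3-[(2R)-lavandulyl]phenyl}ethan-1-one, via lavandulylzinc iodide 14 (not isolated)
Conditions: 9, Zn dust (BrCH2CH2Br/Me3SiCl activation), LiCl, THF, 40 °C; then 13, Pd(OAc)2 (3 mol %), SPhos (6 mol %), THF, 25 → 45 °C
Reagents that add atoms: none
Why: Negishi sp3–sp2 cross-coupling: the alkylzinc halide tolerates the ketone, MOM and silyl ether, and the bulky electron-rich SPhos–palladium catalyst inserts into the di-ortho-substituted C–I bond and lets reductive elimination outrun β-hydride elimination; the stereocentre is not involved.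

Step 9
Reactants: 15 1-{2-(tert-butyldimethylsilyloxy)-4-methoxy-6-(methoxymethoxy)-3-[(2R)-lavandulyl]phenyl}ethan-1-one
Product: 16 1-{2-hydroxy-4-methoxy-6-(methoxymethoxy)-3-[(2R)-lavandulyl]phenyl}ethan-1-one
Conditions: Bu4NF, AcOH, THF, 0 °C → rt
Reagents that add atoms: none
Why: Buffered fluoride desilylation frees the phenol without touching the MOM ether, the ketone or the alkenes.

Step 10
Reactants: 16 1-{2-hydroxy-4-methoxy-6-(methoxymethoxy)-3-[(2R)-lavandulyl]phenyl}ethan-1-one
Product: 17 1-{2-(allyloxy)-4-methoxy-6-(methoxymethoxy)-3-[(2R)-lavandulyl]phenyl}ethan-1-one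
Conditions: allyl bromide, K2CO3, DMF, 50 °C
Reagents that add atoms: allyl bromide (C=CCBr)
Why: Williamson etherification installs a base-stable group that can later be removed under neutral palladium catalysis in the presence of MOM ethers and a sensitive aldol.

Step 11
Reactants: 18 isovanillin (3-hydroxy-4-methoxybenzaldehyde)
Product: 20 4-methoxybenzene-1,3-diol, via aryl formate 19 (not isolated)
Conditions: mCPBA, CH2Cl2, 0 °C → rt; then K2CO3 (cat.), MeOH, rt
Reagents that add atoms: 3-chloroperoxybenzoic acid (O=C(OO)c1cccc(Cl)c1)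
Why: Baeyer–Villiger (Dakin-type) oxidation: the aryl ring para to methoxy migrates in preference to hydride, and the formate is methanolysed to the phenol.

Step 12
Reactants: 20 4-methoxybenzene-1,3-diol
Product: 22 2,4-dihydroxy-5-methoxybenzaldehyde, via iminium chloride 21 (not isolated)
Conditions: POCl3, DMF, MeCN, 0 °C → rt; then H2O, 50 °C
Reagents that add atoms: N,N-dimethylformamide (CN(C)C=O); water (O)
Why: Vilsmeier–Haack formylation attacks the position ortho to one hydroxyl and para to the other, as in resorcinol, rather than the crowded carbon between the two hydroxyls.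

Step 13
Reactants: 22 2,4-dihydroxy-5-methoxybenzaldehyde
Product: 23 5-methoxy-2,4-bis(methoxymethoxy)benzaldehyde
Conditions: MOMCl (3 equiv), K2CO3, DMF, 0 → 40 °C
Reagents that add atoms: chloromethyl methyl ether (COCCl)
Why: Carbonate in DMF alkylates both phenols, including the chelated 2-OH, giving ethers that survive hydroxide, hydroperoxide, SmI2 and Mitsunobu conditions.

Step 14
Reactants: 17 1-{2-(allyloxy)-4-methoxy-6-(methoxymethoxy)-3-[(2R)-lavandulyl]phenyl}ethan-1-one; 23 5-methoxy-2,4-bis(methoxymethoxy)benzaldehyde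
Product: 25 (E)-1-{2-(allyloxy)-4-methoxy-6-(methoxymethoxy)-3-[(2R)-lavandulyl]phenyl}-3-[5-methoxy-2,4-bis(methoxymethoxy)phenyl]prop-2-en-1-one, via aldol adduct 24 (not isolated)
Conditions: KOH, EtOH/H2O, rt, 36 h
Reagents that add atoms: none
Why: Claisen–Schmidt condensation: the ketone enolate adds to the non-enolisable aldehyde (intermolecular aldol) and the adduct dehydrates to the conjugated (E)-enone, joining rings A and B; all ethers are stable to hydroxide.

Step 15
Reactants: 25 the (E)-chalcone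
Product: 26 {2-(allyloxy)-4-methoxy-6-(methoxymethoxy)-3-[(2R)-lavandulyl]phenyl}{(2R,3S)-3-[5-methoxy-2,4-bis(methoxymethoxy)phenyl]oxiran-2-yl}methanone
Conditions: poly-L-leucine (H-[L-Leu]n-OH), urea·H2O2, DBU, THF, rt; filter, use crude at once
Reagents that add atoms: hydrogen peroxide as its urea adduct (OO.NC(N)=O)
Why: Juliá–Colonna epoxidation (Weitz–Scheffer type): the helical poly-L-leucine delivers hydroperoxide to the enone face that gives the trans-(2R,3S)-epoxide, as for chalcone itself, setting the future C-2 configuration; the isolated lavandulyl and allyl alkenes are inert to the nucleophilic oxidant.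

Step 16
Reactants: 26 the (2R,3S)-epoxy ketone
Product: 27 (3R)-1-{2-(allyloxy)-4-methoxy-6-(methoxymethoxy)-3-[(2R)-lavandulyl]phenyl}-3-hydroxy-3-[5-methoxy-2,4-bis(methoxymethoxy)phenyl]propan-1-one
Conditions: SmI2 (2.2 equiv), THF/MeOH, −78 °C
Reagents that add atoms: none
Why: Ketyl formation by SmI2 and β-scission of the Cα–O bond, then protonation of the samarium enolate, gives the aldol product without elimination; the benzylic C–O bond is not broken, so C-3 is (3R).

Step 17
Reactants: 27 the (3R)-β-hydroxy ketone allyl ether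
Product: 28 (3R)-3-hydroxy-1-{2-hydroxy-4-methoxy-6-(methoxymethoxy)-3-[(2R)-lavandulyl]phenyl}-3-[5-methoxy-2,4-bis(methoxymethoxy)phenyl]propan-1-one
Conditions: Pd(PPh3)4 (5 mol %), morpholine, THF, rt
Reagents that add atoms: none
Why: Tsuji–Trost deallylation: zerovalent palladium ionises only the aryl allyl ether and morpholine traps the π-allyl, freeing the one phenol needed for ring closure under neutral conditions that spare the aldol, the MOM ethers and the lavandulyl alkenes.

Step 18
Reactants: 28 the (3R)-phenol-alcohol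
Product: 29 (2S)-7-methoxy-5-(methoxymethoxy)-2-[5-methoxy-2,4-bis(methoxymethoxy)phenyl]-8-[(2R)-lavandulyl]chroman-4-one
Conditions: PPh3, diisopropyl azodicarboxylate (DIAD), THF, 0 °C → rt
Reagents that add atoms: none
Why: Intramolecular Mitsunobu etherification: the only free phenol displaces the alkoxyphosphonium in a 6-exo SN2 step with inversion, turning the (3R)-carbinol into the (2S)-flavanone and fixing the lavandulyl group at C-8.

Step 19
Reactants: 29 the protected (2S)-flavanone
Product: 30 (2S)-2-(2,4-dihydroxy-5-methoxyphenyl)-5-hydroxy-7-methoxy-8-[(2R)-5-methyl-2-(prop-1-en-2-yl)hex-4-en-1-yl]chroman-4-one (target)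
Conditions: HCl (1.25 M in MeOH), THF, rt → 40 °C, monitored
Reagents that add atoms: none
Why: Acid-catalysed acetal exchange with methanol removes the three aryl MOM ethers; the lavandulyl group has no neighbouring free phenol to cyclise onto, and mild acid is chosen to avoid opening the C-2–O bond.

## Compound list

1 | (S)-4-benzyl-2-oxazolidinone | O=C1OC[C@H](Cc2ccccc2)N1 | starting material
2 | 3-methylbut-2-enoyl chloride | CC(C)=CC(Cl)=O | starting material
3 | N-lithio (S)-4-benzyl-2-oxazolidinone | [Li]N1[C@@H](Cc2ccccc2)COC1=O | intermediate (not isolated)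
4 | (4S)-4-benzyl-3-(3-methylbut-2-enoyl)oxazolidin-2-one | CC(C)=CC(=O)N1[C@@H](Cc2ccccc2)COC1=O | intermediate
5 | prenyl bromide (1-bromo-3-methylbut-2-ene) | CC(C)=CCBr | starting material
6 | sodium (Z)-dienolate of 4 | CC(=C)/C=C(\O[Na])N1[C@@H](Cc2ccccc2)COC1=O | intermediate (not isolated)
7 | (4S)-4-benzyl-3-[(2S)-5-methyl-2-(prop-1-en-2-yl)hex-4-enoyl]oxazolidin-2-one | CC(C)=CC[C@@H](C(C)=C)C(=O)N1[C@@H](Cc2ccccc2)COC1=O | intermediate
8 | (S)-lavandulol, (2S)-5-methyl-2-(prop-1-en-2-yl)hex-4-en-1-ol | CC(C)=CC[C@@H](C(C)=C)CO | intermediate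
9 | (S)-lavandulyl iodide, (3S)-3-(iodomethyl)-2,6-dimethylhepta-1,5-diene | CC(C)=CC[C@@H](C(C)=C)CI | intermediate
10 | 1-(2,6-dihydroxy-4-methoxyphenyl)ethan-1-one | CC(=O)c1c(O)cc(OC)cc1O | starting material
11 | 1-[2-hydroxy-4-methoxy-6-(methoxymethoxy)phenyl]ethan-1-one | CC(=O)c1c(O)cc(OC)cc1OCOC | intermediate
12 | 1-[2-hydroxy-3-iodo-4-methoxy-6-(methoxymethoxy)phenyl]ethan-1-one | CC(=O)c1c(O)c(I)c(OC)cc1OCOC | intermediate
13 | 1-[2-(tert-butyldimethylsilyloxy)-3-iodo-4-methoxy-6-(methoxymethoxy)phenyl]ethan-1-one | CC(=O)c1c(O[Si](C)(C)C(C)(C)C)c(I)c(OC)cc1OCOC | intermediate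
14 | [(2S)-5-methyl-2-(prop-1-en-2-yl)hex-4-en-1-yl]zinc iodide | CC(C)=CC[C@@H](C(C)=C)C[Zn]I | intermediate (not isolated)
15 | 1-{2-(tert-butyldimethylsilyloxy)-4-methoxy-6-(methoxymethoxy)-3-[(2R)-5-methyl-2-(prop-1-en-2-yl)hex-4-en-1-yl]phenyl}ethan-1-one | CC(=O)c1c(O[Si](C)(C)C(C)(C)C)c(C[C@@H](CC=C(C)C)C(C)=C)c(OC)cc1OCOC | intermediate
16 | 1-{2-hydroxy-4-methoxy-6-(methoxymethoxy)-3-[(2R)-lavandulyl]phenyl}ethan-1-one | CC(=O)c1c(O)c(C[C@@H](CC=C(C)C)C(C)=C)c(OC)cc1OCOC | intermediate
17 | 1-{2-(allyloxy)-4-methoxy-6-(methoxymethoxy)-3-[(2R)-lavandulyl]phenyl}ethan-1-one | CC(=O)c1c(OCC=C)c(C[C@@H](CC=C(C)C)C(C)=C)c(OC)cc1OCOC | intermediate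
18 | isovanillin (3-hydroxy-4-methoxybenzaldehyde) | COc1ccc(C=O)cc1O | starting material
19 | 3-hydroxy-4-methoxyphenyl formate | COc1ccc(OC=O)cc1O | intermediate (not isolated)
20 | 4-methoxybenzene-1,3-diol | COc1ccc(O)cc1O | intermediate
21 | N-[(2,4-dihydroxy-5-methoxyphenyl)methylidene]-N-methylmethanaminium chloride | C[N+](C)=Cc1cc(OC)c(O)cc1O.[Cl-] | intermediate (not isolated)
22 | 2,4-dihydroxy-5-methoxybenzaldehyde | O=Cc1cc(OC)c(O)cc1O | intermediate
23 | 5-methoxy-2,4-bis(methoxymethoxy)benzaldehyde | O=Cc1cc(OC)c(OCOC)cc1OCOC | intermediate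
24 | aldol adduct, 3-hydroxy ketone as both C-3 epimers (lavandulyl 2R) | C=CCOc1c(C[C@@H](CC=C(C)C)C(C)=C)c(OC)cc(OCOC)c1C(=O)CC(O)c1cc(OC)c(OCOC)cc1OCOC | intermediate (not isolated)
25 | (E)-1-{2-(allyloxy)-4-methoxy-6-(methoxymethoxy)-3-[(2R)-lavandulyl]phenyl}-3-[5-methoxy-2,4-bis(methoxymethoxy)phenyl]prop-2-en-1-one | C=CCOc1c(C[C@@H](CC=C(C)C)C(C)=C)c(OC)cc(OCOC)c1C(=O)/C=C/c1cc(OC)c(OCOC)cc1OCOC | intermediate
26 | {2-(allyloxy)-4-methoxy-6-(methoxymethoxy)-3-[(2R)-lavandulyl]phenyl}{(2R,3S)-3-[5-methoxy-2,4-bis(methoxymethoxy)phenyl]oxiran-2-yl}methanone | C=CCOc1c(C[C@@H](CC=C(C)C)C(C)=C)c(OC)cc(OCOC)c1C(=O)[C@@H]2O[C@H]2c3cc(OC)c(OCOC)cc3OCOC | intermediate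
27 | (3R)-1-{2-(allyloxy)-4-methoxy-6-(methoxymethoxy)-3-[(2R)-lavandulyl]phenyl}-3-hydroxy-3-[5-methoxy-2,4-bis(methoxymethoxy)phenyl]propan-1-one | C=CCOc1c(C[C@@H](CC=C(C)C)C(C)=C)c(OC)cc(OCOC)c1C(=O)C[C@@H](O)c1cc(OC)c(OCOC)cc1OCOC | intermediate
28 | (3R)-3-hydroxy-1-{2-hydroxy-4-methoxy-6-(methoxymethoxy)-3-[(2R)-lavandulyl]phenyl}-3-[5-methoxy-2,4-bis(methoxymethoxy)phenyl]propan-1-one | Oc1c(C[C@@H](CC=C(C)C)C(C)=C)c(OC)cc(OCOC)c1C(=O)C[C@@H](O)c1cc(OC)c(OCOC)cc1OCOC | intermediate
29 | (2S)-7-methoxy-5-(methoxymethoxy)-2-[5-methoxy-2,4-bis(methoxymethoxy)phenyl]-8-[(2R)-lavandulyl]chroman-4-one | C=C(C)[C@H](CC=C(C)C)Cc1c(OC)cc(OCOC)c2c1O[C@H](c1cc(OC)c(OCOC)cc1OCOC)CC2=O | intermediate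
30 | (2S)-2-(2,4-dihydroxy-5-methoxyphenyl)-5-hydroxy-7-methoxy-8-[(2R)-5-methyl-2-(prop-1-en-2-yl)hex-4-en-1-yl]chroman-4-one | C=C(C)[C@H](CC=C(C)C)Cc1c(OC)cc(O)c2c1O[C@H](c1cc(OC)c(O)cc1O)CC2=O | target

## Step count and risks

Total steps: 19. Longest linear sequence: 13 steps (1–4, 8–10, 14–19).

Steps most likely to fail:

Step 8 (Negishi coupling). The aryl iodide is flanked by two ortho substituents and the β-branched homoallylic alkyl–palladium can undergo β-hydride elimination to a diene. Fallback: set out from iodide 9; iodine–lithium exchange (t-BuLi, Et2O/pentane, −78 °C) and quenching with 2-isopropoxy-4,4,5,5-tetramethyl-1,3,2-dioxaborolane gives lavandulyl pinacol boronate F1. A Suzuki–Miyaura coupling of F1 with the unprotected iodophenol 12 (Pd(OAc)2, RuPhos, K3PO4, toluene/H2O, 90 °C; free phenols are tolerated) then gives phenol 16 directly. The route is rejoined at 16, and steps 7 and 9 drop out.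

Step 15 (asymmetric epoxidation). The twisted 2',6'-dioxygenated aroyl group and the electron-rich, ortho-substituted ring B may lower rate and face selectivity, and the epoxide next to a trioxygenated arene is acid-labile. Fallback: set out from chalcone 25; copper-catalysed asymmetric conjugate borylation (CuCl, NaOt-Bu, a Josiphos ligand of the antipode that gives the 3R adduct, B2pin2, MeOH, THF, rt) gives β-boryl ketone F2. Oxidation with NaBO3·4H2O in THF/H2O replaces boron by hydroxyl with retention. The route is rejoined at the (3R)-β-hydroxy ketone 27, with no epoxide and no SmI2 step.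

Step 18 (Mitsunobu cyclisation). The carbinol sits beside a very electron-rich arene, so the alkoxyphosphonium may ionise (loss of clean inversion) or eliminate to the chalcone. Fallback: set out from chalcone 25; deallylation (Pd(PPh3)4, morpholine, THF) gives 2'-hydroxychalcone F3. Intramolecular oxa-Michael cyclisation (NaOAc, EtOH, reflux, or a quinine-derived bifunctional thiourea for partial catalyst control) gives flavanone 29 together with its (2R)-epimer F4. The two are diastereomers because of the lavandulyl centre and are separated by preparative HPLC. The route is rejoined at 29.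

Further compounds

F1 | step 8 | 2-[(2S)-5-methyl-2-(prop-1-en-2-yl)hex-4-en-1-yl]-4,4,5,5-tetramethyl-1,3,2-dioxaborolane (lavandulyl pinacol boronate) | CC(C)=CC[C@@H](C(C)=C)CB1OC(C)(C)C(C)(C)O1
F2 | step 15 | (3R)-1-{2-(allyloxy)-4-methoxy-6-(methoxymethoxy)-3-[(2R)-lavandulyl]phenyl}-3-[5-methoxy-2,4-bis(methoxymethoxy)phenyl]-3-(4,4,5,5-tetramethyl-1,3,2-dioxaborolan-2-yl)propan-1-one | C=CCOc1c(C[C@@H](CC=C(C)C)C(C)=C)c(OC)cc(OCOC)c1C(=O)C[C@@H](B2OC(C)(C)C(C)(C)O2)c3cc(OC)c(OCOC)cc3OCOC
F3 | step 18 | (E)-1-{2-hydroxy-4-methoxy-6-(methoxymethoxy)-3-[(2R)-lavandulyl]phenyl}-3-[5-methoxy-2,4-bis(methoxymethoxy)phenyl]prop-2-en-1-one | Oc1c(C[C@@H](CC=C(C)C)C(C)=C)c(OC)cc(OCOC)c1C(=O)/C=C/c1cc(OC)c(OCOC)cc1OCOC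
F4 | step 18 | (2R)-7-methoxy-5-(methoxymethoxy)-2-[5-methoxy-2,4-bis(methoxymethoxy)phenyl]-8-[(2R)-lavandulyl]chroman-4-one | C=C(C)[C@H](CC=C(C)C)Cc1c(OC)cc(OCOC)c2c1O[C@@H](c1cc(OC)c(OCOC)cc1OCOC)CC2=O
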